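## Retrosynthetic overview

1. The Z-ylidene C=C between lactone C5 and the chain is cut last, giving acetoxy-polyenynal 21 and ring B epoxy-vinyl butenolide 30 (vinylogous aldol, elimination, then removal of the ring B silyl ether).
2. 21 comes from tetraenynoate 17. The strategy rests on the E-trisubstituted alkene C(CH3)=CH attached directly to the ring A alkyne (ring A–C≡C–C(CH3)=CH–): its methyl and its bond to the next chain carbon are added syn across the terminal alkyne of ring A 1,3-diyne 9 (methylalumination, then Negishi coupling with iodotrienoate 14).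
3. 9 comes from enol triflate 4 and mono-silylated butadiyne (Sonogashira); 14 from (E)-4,4-dimethoxybut-2-enal (Horner–Wadsworth–Emmons, hydrolysis, Takai).
4. 30 comes from the same triflate 4: carbonylation, reduction, Sharpless epoxidation, oxidation, boron-Wittig, Suzuki–Miyaura coupling with 3-bromofuran-2(5H)-one.
5. Ring order: both six-membered carbocycles come intact from (4R,6R)-actinol, the lactone ring is bought as 3-bromofuran-2(5H)-one, and the only ring formed is the oxirane (step 16).

Key step: step 9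

Remark on the chemistry: aldol 32 is carried as a mixture of diastereomers at its two transient stereocentres (carbinol carbon and lactone C5), both of which become sp2 in step 21; silyl diyne 7 and diyne 9 are used as fresh solutions without storage.

## Route

Step 1
Reactants: 1 (4R,6R)-actinol
Product: 2 (4R,6R)-4-[(tert-butyldimethylsilyl)oxy]-2,2,6-trimethylcyclohexan-1-one
Conditions: TBSCl, imidazole, DMF, rt
Reagents that add atoms: tert-butyldimethylsilyl chloride (CC(C)(C)[Si](C)(C)Cl)
Why: Imidazole-promoted silylation of the unhindered secondary alcohol; no stereocentre is touched.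

Step 2
Reactants: 2 silyl ether ketone
Product: 4 (4R)-4-[(tert-butyldimethylsilyl)oxy]-2,6,6-trimethylcyclohex-1-en-1-yl trifluoromethanesulfonate, via lithium enolate 3 (not isolated)
Conditions: LiN(iPr)2, THF, −78 to 0 °C; then PhNTf2, −78 °C to rt
Reagents that add atoms: N-phenylbis(trifluoromethanesulfonimide) (O=S(=O)(N(c1ccccc1)S(=O)(=O)C(F)(F)F)C(F)(F)F)
Why: Enol triflate formation; only C6 carries an α-hydrogen (C2 is quaternary), so a single tetrasubstituted enolate forms and is O-sulfonylated, which removes the C6 stereocentre on purpose and leaves C4 untouched.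

Step 3
Reactants: 5 1,4-bis(trimethylsilyl)buta-1,3-diyne
Product: 7 buta-1,3-diyn-1-yl(trimethyl)silane, via lithium diynide 6 (not isolated)
Conditions: MeLi·LiBr (1.0 equiv), Et2O, rt; then sat. aq. NH4Cl, 0 °C; dried ethereal solution used directly
Reagents that add atoms: none
Why: Selective mono-desilylation: methyllithium attacks one silicon to release the mono-lithium diynide, whose charge protects the second C–Si bond, and protonation gives the mono-capped diyne.

Step 4
Reactants: 4 enol triflate; 7 buta-1,3-diyn-1-yl(trimethyl)silane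
Product: 8 tert-butyldimethyl{[(1R)-3,5,5-trimethyl-4-[4-(trimethylsilyl)buta-1,3-diyn-1-yl]cyclohex-3-en-1-yl]oxy}silane
Conditions: Pd(PPh3)4 (5 mol %), CuI (10 mol %), iPr2NH, DMF (degassed), rt
Reagents that add atoms: none
Why: Sonogashira coupling of an alkenyl triflate with a terminal alkyne; the silyl cap blocks the far terminus so only one C(sp2)–C(sp) bond forms, and degassing suppresses oxidative homocoupling.

Step 5
Reactants: 8 silyl-capped ring A diyne
Product: 9 ring A 1,3-diyne, {[(1R)-4-(buta-1,3-diyn-1-yl)-3,5,5-trimethylcyclohex-3-en-1-yl]oxy}(tert-butyl)dimethylsilane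
Conditions: K2CO3 (cat.), MeOH/THF, 0 °C; used at once
Reagents that add atoms: none
Why: Base-catalysed methanolysis of the alkynyl C–Si bond; the secondary tert-butyldimethylsilyl ether is stable to these conditions.

Step 6
Reactants: 10 triethyl 2-phosphonopropionate; 11 (E)-4,4-dimethoxybut-2-enal
Product: 12 ethyl (2E,4E)-6,6-dimethoxy-2-methylhexa-2,4-dienoate
Conditions: LiCl, DBU, MeCN, 0 °C to rt
Reagents that add atoms: none
Why: Horner–Wadsworth–Emmons olefination under Masamune–Roush conditions; the stabilised α-methyl phosphonate should give the E-trisubstituted enoate, and the acetal is inert to the mild base.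

Step 7
Reactants: 12 dienoate acetal
Product: 13 ethyl (2E,4E)-2-methyl-6-oxohexa-2,4-dienoate
Conditions: 1 M aq. HCl (cat.), THF, rt
Reagents that add atoms: water (O)
Why: Acid-catalysed acetal hydrolysis; the conjugated dienoate tolerates dilute acid and the all-E geometry is the thermodynamic one.

Step 8
Reactants: 13 aldehyde ester
Product: 14 ethyl (2E,4E,6E)-7-iodo-2-methylhepta-2,4,6-trienoate
Conditions: CrCl2 (6 equiv), CHI3 (2 equiv), THF/1,4-dioxane, 0 °C to rt, dark
Reagents that add atoms: iodoform (IC(I)I)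
Why: Takai olefination; the geminal dichromium species from iodoform adds to the aldehyde and eliminates to the E-iodoalkene, and the ester is inert to CrCl2.

Step 9
Reactants: 9 ring A 1,3-diyne; 14 iodotrienoate
Product: 17 ethyl (2E,4E,6E,8E)-11-[(4R)-4-[(tert-butyldimethylsilyl)oxy]-2,6,6-trimethylcyclohex-1-en-1-yl]-2,9-dimethylundeca-2,4,6,8-tetraen-10-ynoate, via alkenylalane 15 (not isolated), via alkenylzinc chloride 16 (not isolated)
Conditions: AlMe3 (2.5 equiv), Cp2ZrCl2 (0.25 equiv), CH2Cl2, 0 °C to rt; excess AlMe3 removed in vacuo; then THF, ZnCl2 (1 equiv), 14, Pd(PPh3)4 (5 mol %), rt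
Reagents that add atoms: trimethylaluminium (C[Al](C)C)
Why: Cp2ZrCl2 activates AlMe3 to a zirconium–aluminium methyl species that adds methyl and metal syn across the terminal C≡C–H of 9, methyl to the internal carbon and aluminium to the terminal one, giving alkenylalane 15 (zirconium-catalysed carboalumination, the Negishi methylalumination, applied here to the terminal alkyne of a conjugated diyne, which is used less often than an enyne). Transmetalation to zinc and palladium-catalysed Negishi coupling with iodide 14 (oxidative addition, transmetalation, reductive elimination) proceed with retention at both sp2 carbons, so the C–CH3 bond and the adjacent sp2–sp2 bond are made in one flask. No ring is closed and no stereocentre is created. The step needs internal-methyl regiochemistry and syn addition, which together with retention fix the E alkene (alkynyl trans to the chain), and chemoselectivity for the terminal over the internal alkyne. The internal alkyne is disubstituted and shielded by the gem-dimethyl and vinylic methyl groups of ring A, so it should stay inert. Excess AlMe3 is removed before the ester-bearing iodide is added, and the silyl ether is inert to the alane.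

Step 10
Reactants: 17 ring A tetraenynoate
Product: 18 (2E,4E,6E,8E)-11-[(4R)-4-[(tert-butyldimethylsilyl)oxy]-2,6,6-trimethylcyclohex-1-en-1-yl]-2,9-dimethylundeca-2,4,6,8-tetraen-10-yn-1-ol
Conditions: iBu2AlH (2.5 equiv), CH2Cl2, −78 °C; aq. potassium sodium tartrate work-up
Reagents that add atoms: none
Why: 1,2-Reduction of the conjugated ester to the allylic alcohol by the aluminium hydride; alkyne, polyene and silyl ether are inert at −78 °C.

Step 11
Reactants: 18 silyl ether alcohol
Product: 19 (2E,4E,6E,8E)-11-[(4R)-4-hydroxy-2,6,6-trimethylcyclohex-1-en-1-yl]-2,9-dimethylundeca-2,4,6,8-tetraen-10-yn-1-ol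
Conditions: Bu4NF, THF, 0 °C to rt
Reagents that add atoms: none
Why: Fluoride cleavage of the silyl ether, done at the alcohol stage so that no base-sensitive polyenal is exposed to fluoride.

Step 12
Reactants: 19 diol
Product: 20 (2E,4E,6E,8E)-11-[(4R)-4-hydroxy-2,6,6-trimethylcyclohex-1-en-1-yl]-2,9-dimethylundeca-2,4,6,8-tetraen-10-ynal
Conditions: MnO2 (activated, excess), CH2Cl2, rt, dark
Reagents that add atoms: none
Why: Chemoselective MnO2 oxidation of the allylic (polyenylic) primary alcohol; the ring alcohol is homoallylic and is not oxidised.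

Step 13
Reactants: 20 hydroxy aldehyde
Product: 21 (1R)-4-[(3E,5E,7E,9E)-3,10-dimethyl-11-oxoundeca-3,5,7,9-tetraen-1-yn-1-yl]-3,5,5-trimethylcyclohex-3-en-1-yl acetate
Conditions: Ac2O, pyridine, DMAP (cat.), CH2Cl2, 0 °C to rt
Reagents that add atoms: acetic anhydride (CC(=O)OC(C)=O)
Why: DMAP-catalysed acetylation of the secondary alcohol with retention at carbon; the non-enolisable aldehyde is unaffected.

Step 14
Reactants: 4 enol triflate
Product: 22 methyl (4R)-4-[(tert-butyldimethylsilyl)oxy]-2,6,6-trimethylcyclohex-1-ene-1-carboxylate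
Conditions: Pd(OAc)2 (5 mol %), PPh3 (10 mol %), CO (1 atm), MeOH, Et3N, DMF, 60 °C
Reagents that add atoms: carbon monoxide ([C-]#[O+]); methanol (CO)
Why: Palladium-catalysed alkoxycarbonylation of the enol triflate (oxidative addition, CO insertion, methanolysis of the acylpalladium).

Step 15
Reactants: 22 methyl ester
Product: 23 [(4R)-4-[(tert-butyldimethylsilyl)oxy]-2,6,6-trimethylcyclohex-1-en-1-yl]methanol
Conditions: iBu2AlH (2.5 equiv), CH2Cl2, −78 to 0 °C
Reagents that add atoms: none
Why: Aluminium hydride reduction of the conjugated ester to the allylic alcohol needed for directed epoxidation.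

Step 16
Reactants: 23 allylic alcohol
Product: 24 [(1R,4S,6R)-4-[(tert-butyldimethylsilyl)oxy]-2,2,6-trimethyl-7-oxabicyclo[4.1.0]heptan-1-yl]methanol
Conditions: Ti(OiPr)4, D-(−)-diethyl tartrate, tBuOOH, 4 Å MS, CH2Cl2, −20 °C
Reagents that add atoms: tert-butyl hydroperoxide (CC(C)(C)OO)
Why: Sharpless asymmetric epoxidation; the titanium complex of D-(−)-tartrate delivers oxygen under reagent control to the alkene face anti to the C4 silyloxy group, setting both oxirane carbons (1R,6R).

Step 17
Reactants: 24 epoxy alcohol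
Product: 25 (1S,4S,6R)-4-[(tert-butyldimethylsilyl)oxy]-2,2,6-trimethyl-7-oxabicyclo[4.1.0]heptane-1-carbaldehyde
Conditions: nPr4N[RuO4] (5 mol %), N-methylmorpholine N-oxide, 4 Å MS, CH2Cl2, rt
Reagents that add atoms: none
Why: Ley–Griffith oxidation under neutral conditions; the aldehyde has no α-hydrogen, and the oxirane is not exposed to acid.

Step 18
Reactants: 25 epoxy aldehyde; 26 bis(4,4,5,5-tetramethyl-1,3,2-dioxaborolan-2-yl)methane
Product: 28 2-[(E)-2-[(1S,4S,6R)-4-[(tert-butyldimethylsilyl)oxy]-2,2,6-trimethyl-7-oxabicyclo[4.1.0]heptan-1-yl]ethenyl]-4,4,5,5-tetramethyl-1,3,2-dioxaborolane, via lithiated diborylmethane 27 (not isolated)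
Conditions: LiTMP (lithium 2,2,6,6-tetramethylpiperidide), 26, THF, 0 °C; then 25, −78 °C to rt
Reagents that add atoms: none
Why: Boron-Wittig olefination; the α-boryl carbanion adds to the aldehyde and syn B–O elimination from the less crowded adduct should give the trans-alkenyl boronate, with no Lewis acid reaching the oxirane.

Step 19
Reactants: 28 alkenyl boronate; 29 3-bromofuran-2(5H)-one
Product: 30 3-[(E)-2-[(1S,4S,6R)-4-[(tert-butyldimethylsilyl)oxy]-2,2,6-trimethyl-7-oxabicyclo[4.1.0]heptan-1-yl]ethenyl]furan-2(5H)-one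
Conditions: PdCl2(MeCN)2 (5 mol %), AsPh3 (20 mol %), Ag2O, THF/H2O, 50 °C
Reagents that add atoms: none
Why: Suzuki–Miyaura coupling with retention of the E alkene; the α-bromo butenolide adds readily to zerovalent palladium, Ag2O activates the boronate without soluble base that would open the lactone, and the tetrasubstituted vinyl oxirane is too hindered to be ionised by the catalyst.

Step 20
Reactants: 30 epoxy-vinyl butenolide; 21 acetoxy polyenynal
Product: 32 aldol adduct of 21 at lactone C5 of 30 (δ-hydroxy butenolide; diastereomer mixture), via lithium furanolate 31 (not isolated)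
Conditions: LiN(iPr)2 (1.05 equiv), THF, −78 °C; then 21, −78 °C; AcOH quench at −78 °C
Reagents that add atoms: none
Why: Vinylogous aldol addition; γ-deprotonation gives an aromatic 2-furanolate whose C3 is blocked by the dienyl substituent, so the non-enolisable aldehyde should be attacked by C5, and the two new stereocentres form without control because both are erased in step 21.

Step 21
Reactants: 32 aldol adduct
Product: 34 O-silyl ether of the target with the (Z)-ylidene butenolide in place, via mesylate 33 (not isolated)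
Conditions: MsCl, Et3N, CH2Cl2, −40 °C; then DBU, −40 to 0 °C, dark
Reagents that add atoms: none
Why: Sulfonylation then base-induced elimination through the furanolate (E1cB); the leaving group departs from the conformer that places the polyene chain syn to the ring oxygen and away from C4–H, which should give the Z isomer, also the thermodynamically preferred one.

Step 22
Reactants: 34 silyl-protected target
Product: 35 target CNP0337675.1 (pyrrhoxanthin)
Conditions: Bu4NF, AcOH (1:1), THF, 0 °C to rt, dark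
Reagents that add atoms: none
Why: Buffered fluoride desilylation; near-neutral conditions should spare the acetate, the ylidene lactone and the acid-sensitive vinyl oxirane, and no stereocentre is touched.

## Compound list

1 | (4R,6R)-4-hydroxy-2,2,6-trimethylcyclohexan-1-one ((4R,6R)-actinol) | O[C@@H]1C[C@@H](C)C(=O)C(C)(C)C1 | starting material
2 | (4R,6R)-4-[(tert-butyldimethylsilyl)oxy]-2,2,6-trimethylcyclohexan-1-one | CC(C)(C)[Si](C)(C)O[C@@H]1C[C@@H](C)C(=O)C(C)(C)C1 | intermediate
3 | lithium (4R)-4-[(tert-butyldimethylsilyl)oxy]-2,6,6-trimethylcyclohex-1-en-1-olate | CC(C)(C)[Si](C)(C)O[C@@H]1CC(C)=C(O[Li])C(C)(C)C1 | intermediate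
4 | (4R)-4-[(tert-butyldimethylsilyl)oxy]-2,6,6-trimethylcyclohex-1-en-1-yl trifluoromethanesulfonate | CC(C)(C)[Si](C)(C)O[C@@H]1CC(C)=C(OS(=O)(=O)C(F)(F)F)C(C)(C)C1 | intermediate
5 | 1,4-bis(trimethylsilyl)buta-1,3-diyne | C[Si](C)(C)C#CC#C[Si](C)(C)C | starting material
6 | lithium 4-(trimethylsilyl)buta-1,3-diyn-1-ide | [Li]C#CC#C[Si](C)(C)C | intermediate
7 | buta-1,3-diyn-1-yl(trimethyl)silane | C#CC#C[Si](C)(C)C | intermediate
8 | tert-butyldimethyl{[(1R)-3,5,5-trimethyl-4-[4-(trimethylsilyl)buta-1,3-diyn-1-yl]cyclohex-3-en-1-yl]oxy}silane | CC(C)(C)[Si](C)(C)O[C@@H]1CC(C)=C(C#CC#C[Si](C)(C)C)C(C)(C)C1 | intermediate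
9 | ring A 1,3-diyne, {[(1R)-4-(buta-1,3-diyn-1-yl)-3,5,5-trimethylcyclohex-3-en-1-yl]oxy}(tert-butyl)dimethylsilane | CC(C)(C)[Si](C)(C)O[C@@H]1CC(C)=C(C#CC#C)C(C)(C)C1 | intermediate
10 | triethyl 2-phosphonopropionate | CCOC(=O)C(C)P(=O)(OCC)OCC | starting material
11 | (E)-4,4-dimethoxybut-2-enal | COC(OC)/C=C/C=O | starting material
12 | ethyl (2E,4E)-6,6-dimethoxy-2-methylhexa-2,4-dienoate | CCOC(=O)/C(C)=C/C=C/C(OC)OC | intermediate
13 | ethyl (2E,4E)-2-methyl-6-oxohexa-2,4-dienoate | CCOC(=O)/C(C)=C/C=C/C=O | intermediate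
14 | ethyl (2E,4E,6E)-7-iodo-2-methylhepta-2,4,6-trienoate | CCOC(=O)/C(C)=C/C=C/C=C/I | intermediate
15 | alkenylalane, dimethyl[(1E)-4-[(4R)-4-[(tert-butyldimethylsilyl)oxy]-2,6,6-trimethylcyclohex-1-en-1-yl]-2-methylbut-1-en-3-yn-1-yl]alumane | CC(C)(C)[Si](C)(C)O[C@@H]1CC(C)=C(C#C/C(C)=C/[Al](C)C)C(C)(C)C1 | intermediate
16 | alkenylzinc chloride, chloro[(1E)-4-[(4R)-4-[(tert-butyldimethylsilyl)oxy]-2,6,6-trimethylcyclohex-1-en-1-yl]-2-methylbut-1-en-3-yn-1-yl]zinc | CC(C)(C)[Si](C)(C)O[C@@H]1CC(C)=C(C#C/C(C)=C/[Zn]Cl)C(C)(C)C1 | intermediate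
17 | ring A tetraenynoate, ethyl (2E,4E,6E,8E)-11-[(4R)-4-[(tert-butyldimethylsilyl)oxy]-2,6,6-trimethylcyclohex-1-en-1-yl]-2,9-dimethylundeca-2,4,6,8-tetraen-10-ynoate | CC(C)(C)[Si](C)(C)O[C@@H]1CC(C)=C(C#C/C(C)=C/C=C/C=C/C=C(C)/C(=O)OCC)C(C)(C)C1 | intermediate
18 | (2E,4E,6E,8E)-11-[(4R)-4-[(tert-butyldimethylsilyl)oxy]-2,6,6-trimethylcyclohex-1-en-1-yl]-2,9-dimethylundeca-2,4,6,8-tetraen-10-yn-1-ol | CC(C)(C)[Si](C)(C)O[C@@H]1CC(C)=C(C#C/C(C)=C/C=C/C=C/C=C(C)/CO)C(C)(C)C1 | intermediate
19 | (2E,4E,6E,8E)-11-[(4R)-4-hydroxy-2,6,6-trimethylcyclohex-1-en-1-yl]-2,9-dimethylundeca-2,4,6,8-tetraen-10-yn-1-ol | O[C@@H]1CC(C)=C(C#C/C(C)=C/C=C/C=C/C=C(C)/CO)C(C)(C)C1 | intermediate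
20 | (2E,4E,6E,8E)-11-[(4R)-4-hydroxy-2,6,6-trimethylcyclohex-1-en-1-yl]-2,9-dimethylundeca-2,4,6,8-tetraen-10-ynal | O[C@@H]1CC(C)=C(C#C/C(C)=C/C=C/C=C/C=C(C)/C=O)C(C)(C)C1 | intermediate
21 | (1R)-4-[(3E,5E,7E,9E)-3,10-dimethyl-11-oxoundeca-3,5,7,9-tetraen-1-yn-1-yl]-3,5,5-trimethylcyclohex-3-en-1-yl acetate | CC(=O)O[C@@H]1CC(C)=C(C#C/C(C)=C/C=C/C=C/C=C(C)/C=O)C(C)(C)C1 | intermediate
22 | methyl (4R)-4-[(tert-butyldimethylsilyl)oxy]-2,6,6-trimethylcyclohex-1-ene-1-carboxylate | CC(C)(C)[Si](C)(C)O[C@@H]1CC(C)=C(C(=O)OC)C(C)(C)C1 | intermediate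
23 | [(4R)-4-[(tert-butyldimethylsilyl)oxy]-2,6,6-trimethylcyclohex-1-en-1-yl]methanol | CC(C)(C)[Si](C)(C)O[C@@H]1CC(C)=C(CO)C(C)(C)C1 | intermediate
24 | [(1R,4S,6R)-4-[(tert-butyldimethylsilyl)oxy]-2,2,6-trimethyl-7-oxabicyclo[4.1.0]heptan-1-yl]methanol (oxirane anti to the silyloxy group) | OC[C@@]12O[C@]1(C)C[C@@H](O[Si](C)(C)C(C)(C)C)CC2(C)C | intermediate
25 | (1S,4S,6R)-4-[(tert-butyldimethylsilyl)oxy]-2,2,6-trimethyl-7-oxabicyclo[4.1.0]heptane-1-carbaldehyde | O=C[C@@]12O[C@]1(C)C[C@@H](O[Si](C)(C)C(C)(C)C)CC2(C)C | intermediate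
26 | bis(4,4,5,5-tetramethyl-1,3,2-dioxaborolan-2-yl)methane | CC1(C)OB(CB2OC(C)(C)C(C)(C)O2)OC1(C)C | starting material
27 | lithio-bis(4,4,5,5-tetramethyl-1,3,2-dioxaborolan-2-yl)methane | [Li]C(B1OC(C)(C)C(C)(C)O1)B1OC(C)(C)C(C)(C)O1 | intermediate
28 | 2-[(E)-2-[(1S,4S,6R)-4-[(tert-butyldimethylsilyl)oxy]-2,2,6-trimethyl-7-oxabicyclo[4.1.0]heptan-1-yl]ethenyl]-4,4,5,5-tetramethyl-1,3,2-dioxaborolane | CC1(C)OB(/C=C/[C@@]23O[C@]2(C)C[C@@H](O[Si](C)(C)C(C)(C)C)CC3(C)C)OC1(C)C | intermediate
29 | 3-bromofuran-2(5H)-one | O=C1OCC=C1Br | starting material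
30 | 3-[(E)-2-[(1S,4S,6R)-4-[(tert-butyldimethylsilyl)oxy]-2,2,6-trimethyl-7-oxabicyclo[4.1.0]heptan-1-yl]ethenyl]furan-2(5H)-one | O=C1OCC=C1/C=C/[C@@]23O[C@]2(C)C[C@@H](O[Si](C)(C)C(C)(C)C)CC3(C)C | intermediate
31 | lithium 2-furanolate of 30 | [Li]Oc1occc1/C=C/[C@@]23O[C@]2(C)C[C@@H](O[Si](C)(C)C(C)(C)C)CC3(C)C | intermediate
32 | aldol adduct: 5-(1-hydroxyalkyl)furan-2(5H)-one joining 21 (former aldehyde carbon, now carbinol) to C5 of 30; mixture of diastereomers at the carbinol carbon and lactone C5 | CC(=O)O[C@@H]1CC(C)=C(C#C/C(C)=C/C=C/C=C/C=C(C)/C(O)C2C=C(/C=C/[C@@]34O[C@]3(C)C[C@@H](O[Si](C)(C)C(C)(C)C)CC4(C)C)C(=O)O2)C(C)(C)C1 | intermediate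
33 | methanesulfonate of 32 | CC(=O)O[C@@H]1CC(C)=C(C#C/C(C)=C/C=C/C=C/C=C(C)/C(OS(C)(=O)=O)C2C=C(/C=C/[C@@]34O[C@]3(C)C[C@@H](O[Si](C)(C)C(C)(C)C)CC4(C)C)C(=O)O2)C(C)(C)C1 | intermediate
34 | target with the ring B hydroxyl as tert-butyldimethylsilyl ether; (Z)-ylidene butenolide, all chain alkenes E | CC(=O)O[C@@H]1CC(C)=C(C#C/C(C)=C/C=C/C=C/C=C(C)/C=C2C=C(/C=C/[C@@]34O[C@]3(C)C[C@@H](O[Si](C)(C)C(C)(C)C)CC4(C)C)C(=O)O/2)C(C)(C)C1 | intermediate
35 | CNP0337675.1 (pyrrhoxanthin) | CC(=O)O[C@@H]1CC(C)=C(C#C/C(C)=C/C=C/C=C/C=C(C)/C=C2C=C(/C=C/[C@@]34O[C@]3(C)C[C@@H](O)CC4(C)C)C(=O)O/2)C(C)(C)C1 | target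

## Step count and risks

Total step count: 22. Longest linear sequence: 12 steps (1, 2, 4, 5, 9, 10, 11, 12, 13, 20, 21, 22); the ring B branch from actinol is 11 steps.

Steps most likely to fail:

Step 9. The alane may deprotonate the acidic terminal C–H of the conjugated diyne instead of adding across it, the diyne may oligomerise before carbometalation, or the methyl may add in part to the terminal carbon and erode the alkene geometry. The fallback buys the E-trisubstituted alkene instead of making it. It sets out from triflate 4: Sonogashira coupling with commercial (E)-3-methylpent-2-en-4-yn-1-ol F1 (Pd(PPh3)4, CuI, iPr2NH) would give dienynol F2; Appel bromination (CBr4, PPh3) would give allylic bromide F3, and PPh3 would convert it into phosphonium bromide F4. Wittig olefination of aldehyde ester 13 with the ylide of F4 (NaOMe, CH2Cl2), followed by iodine-catalysed equilibration of the new disubstituted alkene to E, comes back to tetraenynoate 17.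

Step 20. The aldehyde may be attacked by C3 instead of C5 of the furanolate, the adduct may revert by retro-aldol on warming, or the furanolate may open the neighbouring oxirane by vinylogous elimination. The fallback reverses the order of bond formation so that the oxirane never meets an enolate. It sets out from aldehyde 21 and bromofuranone 29: soft enolisation of 29 (TBSOTf, iPr2NEt, CH2Cl2, −78 °C) would give 3-bromo-2-silyloxyfuran F5, which adds in the same flask to 21 (vinylogous Mukaiyama aldol) to give silyl aldol F6; DBU would then expel silanol to give bromo-ylidene butenolide F7 with the Z geometry. Suzuki–Miyaura coupling of F7 with boronate 28 (PdCl2(MeCN)2, AsPh3, Ag2O, THF) comes back to silyl-protected target 34.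

Step 22. Fluoride or adventitious hydroxide may cleave the acetate or open the ylidene lactone, and any acidity may rearrange the vinyl oxirane to a furanoid oxide, before the hindered silyl ether is gone. The fallback removes the silyl group before the last C–C bond is made. It sets out from boronate 28: buffered fluoride (Bu4NF, AcOH) would give hydroxy boronate F8, which is coupled under the same Suzuki–Miyaura conditions with bromo-ylidene butenolide F7 (made from 21 and 29 as in the fallback to step 20) to arrive directly at target 35.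

## Further compounds

F1 | step 9 | (E)-3-methylpent-2-en-4-yn-1-ol | C#C/C(C)=C/CO
F2 | step 9 | (2E)-5-[(4R)-4-[(tert-butyldimethylsilyl)oxy]-2,6,6-trimethylcyclohex-1-en-1-yl]-3-methylpent-2-en-4-yn-1-ol | CC(C)(C)[Si](C)(C)O[C@@H]1CC(C)=C(C#C/C(C)=C/CO)C(C)(C)C1
F3 | step 9 | {[(1R)-4-[(3E)-5-bromo-3-methylpent-3-en-1-yn-1-yl]-3,5,5-trimethylcyclohex-3-en-1-yl]oxy}(tert-butyl)dimethylsilane | CC(C)(C)[Si](C)(C)O[C@@H]1CC(C)=C(C#C/C(C)=C/CBr)C(C)(C)C1
F4 | step 9 | [(2E)-5-[(4R)-4-[(tert-butyldimethylsilyl)oxy]-2,6,6-trimethylcyclohex-1-en-1-yl]-3-methylpent-2-en-4-yn-1-yl]triphenylphosphonium bromide | CC(C)(C)[Si](C)(C)O[C@@H]1CC(C)=C(C#C/C(C)=C/C[P+](c2ccccc2)(c2ccccc2)c2ccccc2)C(C)(C)C1.[Br-]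
F5 | step 20 | 3-bromo-2-[(tert-butyldimethylsilyl)oxy]furan | CC(C)(C)[Si](C)(C)Oc1occc1Br
F6 | step 20 | silyl aldol: 3-bromo-5-[1-(tert-butyldimethylsilyloxy)alkyl]furan-2(5H)-one from 21, diastereomer mixture | CC(=O)O[C@@H]1CC(C)=C(C#C/C(C)=C/C=C/C=C/C=C(C)/C(O[Si](C)(C)C(C)(C)C)C2C=C(Br)C(=O)O2)C(C)(C)C1
F7 | step 20 | (Z)-3-bromo-5-ylidene butenolide carrying the ring A acetoxy polyenyne chain | CC(=O)O[C@@H]1CC(C)=C(C#C/C(C)=C/C=C/C=C/C=C(C)/C=C2C=C(Br)C(=O)O/2)C(C)(C)C1
F8 | step 22 | (1R,3S,6S)-1,5,5-trimethyl-6-[(E)-2-(4,4,5,5-tetramethyl-1,3,2-dioxaborolan-2-yl)ethenyl]-7-oxabicyclo[4.1.0]heptan-3-ol | CC1(C)OB(/C=C/[C@@]23O[C@]2(C)C[C@@H](O)CC3(C)C)OC1(C)C
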